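**Retrosynthetic overview**
- Hernanol has one ring, a γ-butyrolactone (O1, C2=O, C3, C4, C5), with two arylmethyl groups trans on the adjacent carbons C3 and C4. This is the pattern left when a carbon nucleophile (at C4) and a carbon electrophile (at C3) add across the C3=C4 bond of a butenolide.
- Key disconnection: the C4–C(vanillyl) bond is made by 1,4-addition of a lithiated vanillin-derived dithiane to (5R)-5-menthyloxybutenolide, and the C3–CH2Ar bond by benzylation of the resulting enolate with 3,4,5-trimethoxybenzyl bromide, in one flask.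
- Endgame: sulfur and the O-benzyl group are removed reductively; the acetal carbon C5 is reduced to CH2 with loss of menthol, so the controlling stereocentre leaves no trace.
- Ring order: the lactone ring comes from the furan ring of furfural in step 1 and persists through the key step; it is opened and re-closed on the same carbonyl in the last step. No other permanent ring is formed.

Key step: step 5

Assumption: 4-(benzyloxy)-3-methoxybenzaldehyde (O-benzylvanillin) is bought as such, (−)-menthol is the (1R,2S,5R) enantiomer, "menthyl" means (1R,2S,5R)-2-isopropyl-5-methylcyclohexyl, and the lactone is numbered O1, C2(=O), C3, C4, C5 throughout.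

**Route**

Step 1
Reactants: 1 furfural
Product: 2 5-hydroxyfuran-2(5H)-one (racemic lactol)
Conditions: O2, hν (visible), rose bengal (cat.), MeOH, rt
Reagents that add atoms: oxygen, O=O
Why: Dye-sensitised singlet-oxygen [4+2] cycloaddition to the furan gives a 2,5-endoperoxide that methanol solvolyses with loss of the formyl carbon as methyl formate (photo-oxygenation of furfural), leaving the γ-hydroxybutenolide.

Step 2
Reactants: 2 5-hydroxyfuran-2(5H)-one, 3 (−)-menthol
Product: 5 (5R)-5-[(1R,2S,5R)-menthyloxy]furan-2(5H)-one, via (5S)-epimeric menthyloxy butenolide 4 (not isolated)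
Conditions: CSA (cat.), toluene, reflux (Dean–Stark); crystallisation from petroleum ether, −20 °C; mother liquor re-equilibrated with CSA (cat.) and crystallised again
Reagents that add atoms: none
Why: Acid-catalysed acetalisation of the lactol with removal of water gives both C5 epimers, which interconvert under acid; the (5R) diastereomer is the one expected to crystallise, so C5 is set by crystallisation-driven equilibration against the fixed menthyl stereocentres.

Step 3
Reactants: 6 4-(benzyloxy)-3-methoxybenzaldehyde
Product: 7 2-[4-(benzyloxy)-3-methoxyphenyl]-1,3-dithiane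
Conditions: HS(CH2)3SH, BF3·OEt2 (cat.), CH2Cl2, 0 °C → rt
Reagents that add atoms: propane-1,3-dithiol, SCCCS
Why: Lewis acid-catalysed dithioacetalisation of an aromatic aldehyde is fast at 0 °C, and the aryl benzyl ether should tolerate catalytic BF3 at this temperature.

Step 4
Reactants: 8 (3,4,5-trimethoxyphenyl)methanol
Product: 9 5-(bromomethyl)-1,2,3-trimethoxybenzene (3,4,5-trimethoxybenzyl bromide)
Conditions: PBr3, Et2O, 0 °C; used directly
Reagents that add atoms: phosphorus tribromide, BrP(Br)Br
Why: Bromination of an activated benzylic alcohol through its bromophosphite (SN2 by bromide) is reliable, and the labile bromide is used without storage.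

Step 5
Reactants: 7 2-[4-(benzyloxy)-3-methoxyphenyl]-1,3-dithiane, 5 (5R)-5-[(1R,2S,5R)-menthyloxy]furan-2(5H)-one, 9 3,4,5-trimethoxybenzyl bromide
Product: 12 (3R,4R,5R)-4-{2-[4-(benzyloxy)-3-methoxyphenyl]-1,3-dithian-2-yl}-5-[(1R,2S,5R)-menthyloxy]-3-(3,4,5-trimethoxybenzyl)dihydrofuran-2(3H)-one, via 2-lithio-1,3-dithiane 10 (not isolated), via lithium lactone enolate 11 (not isolated)
Conditions: 7, n-BuLi, THF, −78 → −20 °C; 5, THF, −78 °C; then 9, DMPU, −78 °C → rt
Reagents that add atoms: none
Why: n-BuLi removes the benzylic dithiane proton to give the sulfur-stabilised carbanion 10, an acyl-anion equivalent that adds in Michael fashion to C4 of butenolide 5 to form the C4–C(dithiane) bond and the lithium enolate 11. That enolate is then C-benzylated by bromide 9 (SN2) to form the C3–CH2Ar bond. The closest known reaction type is the tandem conjugate addition of lithiated aryl dithianes to 5-alkoxy-2(5H)-furanones with enolate trapping by benzylic bromides. No ring is closed. C4 is set by the resident C5 acetal centre, the anion approaching the face opposite the menthyloxy group (4,5-trans), and C3 is set by the new C4 centre, the bromide approaching opposite the very large dithianyl group (3,4-trans). The step needs 1,4- over 1,2-addition, secured by the soft delocalised dithiane anion in THF, and mono-C-alkylation, secured by the reactive benzylic bromide with DMPU and by the hindered α-position of the product.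

Step 6
Reactants: 12 the all-trans dithianyl acetal lactone
Product: 14 (3R,4R,5R)-4-(4-hydroxy-3-methoxybenzyl)-5-[(1R,2S,5R)-menthyloxy]-3-(3,4,5-trimethoxybenzyl)dihydrofuran-2(3H)-one, via O-benzyl desulfurised acetal lactone 13 (not isolated)
Conditions: Raney Ni (W-2, excess), EtOH, reflux; filter (Celite); then H2 (1 atm), 10% Pd/C, EtOH, rt
Reagents that add atoms: none
Why: Raney nickel hydrogenolyses both benzylic C–S bonds (Mozingo-type desulfurisation), turning the dithiane carbon into the vanillyl CH2 without touching C3, C4 or C5; because nickel can also start to cleave the aryl benzyl ether, the sulfur-free filtrate is hydrogenated over Pd/C so that all material converges on the free phenol under neutral conditions that leave the acetal lactone intact.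

Step 7
Reactants: 14 the phenolic menthyloxy acetal lactone
Product: 17 hernanol (3R,4R)-4-(4-hydroxy-3-methoxybenzyl)-3-(3,4,5-trimethoxybenzyl)dihydrofuran-2(3H)-one, via formyl carboxylate dipotassium salt 15 (not isolated), via hydroxy carboxylate dipotassium salt 16 (not isolated)
Conditions: 14 added to NaBH4, KOH, EtOH/H2O, 0 °C → rt; then aq. HCl (pH 1), rt
Reagents that add atoms: potassium hydroxide, [K+].[OH-] (its oxygen enters the carboxyl group of 15 and 16; one carboxyl oxygen leaves again as water on lactonisation)
Why: Hydroxide opens the pseudo-ester at C2, the freed C5 hemiacetal collapses to the aldehyde with loss of menthol, the borohydride already present reduces it at once to the primary alcohol, and acidification closes the γ-lactone on the original C2 carboxyl (saponification–reduction–lactonisation of a γ-alkoxy lactone); C3 and C4 are untouched provided reduction outruns enolisation of the aldehyde, and C5 ends as CH2.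

**Compound list**
1 | furfural (furan-2-carbaldehyde) | O=Cc1ccco1 | starting material
2 | 5-hydroxyfuran-2(5H)-one (racemic) | O=C1C=CC(O)O1 | intermediate
3 | (−)-menthol, (1R,2S,5R)-2-isopropyl-5-methylcyclohexan-1-ol | C[C@@H]1CC[C@H]([C@@H](C1)O)C(C)C | starting material
4 | (5S)-5-[(1R,2S,5R)-menthyloxy]furan-2(5H)-one | C[C@@H]1CC[C@H]([C@@H](C1)O[C@@H]2C=CC(=O)O2)C(C)C | intermediate
5 | (5R)-5-[(1R,2S,5R)-menthyloxy]furan-2(5H)-one | C[C@@H]1CC[C@H]([C@@H](C1)O[C@H]2C=CC(=O)O2)C(C)C | intermediate
6 | 4-(benzyloxy)-3-methoxybenzaldehyde | COc1cc(C=O)ccc1OCc1ccccc1 | starting material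
7 | 2-[4-(benzyloxy)-3-methoxyphenyl]-1,3-dithiane | COc1cc(C2SCCCS2)ccc1OCc1ccccc1 | intermediate
8 | (3,4,5-trimethoxyphenyl)methanol | COc1cc(CO)cc(OC)c1OC | starting material
9 | 5-(bromomethyl)-1,2,3-trimethoxybenzene | COc1cc(CBr)cc(OC)c1OC | intermediate
10 | {2-[4-(benzyloxy)-3-methoxyphenyl]-1,3-dithian-2-yl}lithium | [Li]C1(SCCCS1)c1ccc(OCc2ccccc2)c(OC)c1 | intermediate
11 | lithium (4R,5R)-4-{2-[4-(benzyloxy)-3-methoxyphenyl]-1,3-dithian-2-yl}-5-[(1R,2S,5R)-menthyloxy]-4,5-dihydrofuran-2-olate | C[C@@H]1CC[C@H]([C@@H](C1)O[C@H]2[C@H](C3(c4ccc(OCc5ccccc5)c(OC)c4)SCCCS3)C=C(O[Li])O2)C(C)C | intermediate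
12 | (3R,4R,5R)-4-{2-[4-(benzyloxy)-3-methoxyphenyl]-1,3-dithian-2-yl}-5-[(1R,2S,5R)-menthyloxy]-3-(3,4,5-trimethoxybenzyl)dihydrofuran-2(3H)-one | C[C@@H]1CC[C@H]([C@@H](C1)O[C@H]2[C@H](C3(c4ccc(OCc5ccccc5)c(OC)c4)SCCCS3)[C@@H](Cc3cc(OC)c(OC)c(OC)c3)C(=O)O2)C(C)C | intermediate
13 | (3R,4R,5R)-4-[4-(benzyloxy)-3-methoxybenzyl]-5-[(1R,2S,5R)-menthyloxy]-3-(3,4,5-trimethoxybenzyl)dihydrofuran-2(3H)-one | C[C@@H]1CC[C@H]([C@@H](C1)O[C@H]2[C@H](Cc3ccc(OCc4ccccc4)c(OC)c3)[C@@H](Cc3cc(OC)c(OC)c(OC)c3)C(=O)O2)C(C)C | intermediate
14 | (3R,4R,5R)-4-(4-hydroxy-3-methoxybenzyl)-5-[(1R,2S,5R)-menthyloxy]-3-(3,4,5-trimethoxybenzyl)dihydrofuran-2(3H)-one | C[C@@H]1CC[C@H]([C@@H](C1)O[C@H]2[C@H](Cc3ccc(O)c(OC)c3)[C@@H](Cc3cc(OC)c(OC)c(OC)c3)C(=O)O2)C(C)C | intermediate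
15 | dipotassium (2R,3R)-3-formyl-4-(3-methoxy-4-oxidophenyl)-2-(3,4,5-trimethoxybenzyl)butanoate | COc1cc(C[C@@H](C=O)[C@@H](Cc2cc(OC)c(OC)c(OC)c2)C(=O)[O-])ccc1[O-].[K+].[K+] | intermediate
16 | dipotassium (2R,3R)-3-(hydroxymethyl)-4-(3-methoxy-4-oxidophenyl)-2-(3,4,5-trimethoxybenzyl)butanoate | COc1cc(C[C@@H](CO)[C@@H](Cc2cc(OC)c(OC)c(OC)c2)C(=O)[O-])ccc1[O-].[K+].[K+] | intermediate
17 | hernanol, (3R,4R)-4-(4-hydroxy-3-methoxybenzyl)-3-(3,4,5-trimethoxybenzyl)dihydrofuran-2(3H)-one | COc1cc(C[C@H]2COC(=O)[C@@H]2Cc2cc(OC)c(OC)c(OC)c2)ccc1O | target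

**Step count and risks**

Total step count: 7. Longest linear sequence: 5 steps (steps 1, 2, 5, 6, 7).

Steps most likely to fail, riskiest first:

Step 5. The enolate 11 sits next to the very large dithianyl group, so its benzylation may be slow. Proton transfer, retro-Michael loss of the dithiane anion or erosion of the trans selectivity could then compete while the mixture warms. The fallback separates the two bond formations. It sets out from 5 and 7: the conjugate addition is run as before but stopped by a cold NH4Cl quench, giving the C3-unsubstituted adduct (4R,5R)-4-{2-[4-(benzyloxy)-3-methoxyphenyl]-1,3-dithian-2-yl}-5-[(1R,2S,5R)-menthyloxy]dihydrofuran-2(3H)-one F1, which is purified by crystallisation. Its enolate is then regenerated with LDA in THF at −78 °C and alkylated with 9 in the presence of DMPU, again anti to the C4 substituent. This comes back to the route at 12.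

Step 7. The transient aldehyde 15 has its α-hydrogen at C4 and is formed in alkali. If hydride delivery is slower than enolisation, C4 epimerises and cis-lactone would contaminate the product; opening of the hindered pseudo-ester may also be incomplete. The fallback avoids strong base. It sets out from 14: the menthyl acetal is hydrolysed under acid (2 M HCl/dioxane, 60 °C) to the lactol (3R,4R)-5-hydroxy-4-(4-hydroxy-3-methoxybenzyl)-3-(3,4,5-trimethoxybenzyl)dihydrofuran-2(3H)-one F2 (mixture of C5 anomers), with menthol removed at this stage. The ring-opened formyl acid form of the lactol is then reduced with NaBH4 in EtOH/aq. NaHCO3 at 0 °C, and acidification closes the lactone. This comes back to the route at 17.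

Step 6. The two C–S bonds sit on a carbon shielded by the lactone ring and the menthyl acetal, so hydrogenolysis on the nickel surface may stall at a partly desulfurised stage or vary with the catalyst batch. Residual sulfur would then poison the palladium stage. The fallback replaces the surface reaction by a homolytic desulfurisation in solution. It sets out from 12: Bu3SnH (excess) and AIBN in refluxing toluene cleave both benzylic C–S bonds through the stabilised benzylic radical and give 13, which is isolated and freed of tin (KF work-up, chromatography). The Pd/C hydrogenolysis of step 6 is then applied to 13. This comes back to the route at 14, and no compound outside the list is made on this way (F0).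

Further compounds
F1 | step 5 | (4R,5R)-4-{2-[4-(benzyloxy)-3-methoxyphenyl]-1,3-dithian-2-yl}-5-[(1R,2S,5R)-menthyloxy]dihydrofuran-2(3H)-one | C[C@@H]1CC[C@H]([C@@H](C1)O[C@H]2[C@H](C3(c4ccc(OCc5ccccc5)c(OC)c4)SCCCS3)CC(=O)O2)C(C)C
F2 | step 7 | (3R,4R)-5-hydroxy-4-(4-hydroxy-3-methoxybenzyl)-3-(3,4,5-trimethoxybenzyl)dihydrofuran-2(3H)-one (C5 anomers) | COc1cc(C[C@H]2C(O)OC(=O)[C@@H]2Cc2cc(OC)c(OC)c(OC)c2)ccc1O
F0 | step 6 | none | none
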